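**Plan**

1. Retrosynthetic cuts: the O8 ester and O11 acetate; C11–CH3 (lactone-enolate methylation); O6–C12 and C7–C11 (lactonisation and glyoxylate aldol on a C6 ketone); vinyl and isopropenyl are rejoined C1–C4 (retro-ethenolysis) to a cis-fused 1-methylcyclobutene, traced back via a cyclobutanone to a methylidenecyclobutane; C10–C1 and C5–C4 (retro-[2+2]) give (R)-5-silyloxy-3-methylcyclohex-2-enone and allene.
2. Enabling feature: the vinyl group on quaternary C10 and the isopropenyl group on C5 are cis on adjacent ring carbons, and C6 next to C5 is oxygenated. C5=C10 can therefore be the α,β-bond of a C6 enone, and C1 and C4 can be tied into a four-membered ring C10–C1–C4–C5.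
3. Forward ring order: cyclohexenone (aldol condensation), then cyclobutane (photocycloaddition), then γ-lactone (aldol, reduction, methylation), then cyclobutene, then ring opening with ethylene, which releases both alkenes last, then two acylations.
4. Stereochemistry: C8 from an amine-catalysed desymmetrisation; C5 and C10 anti to O8 and mutually cis from the photocycloaddition; C7 anti to O8; C6 by equatorial hydride attack; C11 by convex-face methylation.
5. The cyclobutane keeps the 1,5-diene masked through all enolate, hydride and ozonolysis steps, and its strain drives the unmasking.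

Key step: step 4

Convention: elemane numbering as in the target is used for all compounds. C10 carries CH3 and C1(=C2); C5 carries C4(=C3)(C15); C6 carries the lactone O; C7 carries C11(C13)–C12; C8 carries the ester O; C9 is CH2. The α-face is the ring face carrying C1 on C10, C4 on C5, O on C6 and C11 on C7. The β-face carries the C10 methyl and O8. At C11 the methyl lies on the lactone face of H6/H7 and the oxygen on the face of C5/C8.

Assumption: the quinidine-derived primary amine is taken to give the (R)-enone 5 from a 4-silyloxy-heptanedione; if a test run shows the opposite sense, the quinine-derived pseudoenantiomer is used.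

**Route**

Step 1
Reactants: 1 hepta-1,6-dien-4-ol
Product: 2 tert-butyl(hepta-1,6-dien-4-yloxy)dimethylsilane
Conditions: TBSCl, imidazole, DMF, rt
Reagents that add atoms: tert-butyldimethylsilyl chloride, CC(C)(C)[Si](C)(C)Cl
Why: Imidazole-assisted silylation of a secondary alcohol whose carbinol carbon is still prochiral, so no stereochemistry is involved.

Step 2
Reactants: 2 tert-butyl(hepta-1,6-dien-4-yloxy)dimethylsilane
Product: 3 4-[(tert-butyldimethylsilyl)oxy]heptane-2,6-dione
Conditions: PdCl2 (10 mol %), CuCl (cat.), O2 (1 atm), DMF/H2O 7:1, rt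
Reagents that add atoms: water, O (the carbonyl oxygen; regenerated from dioxygen, O=O)
Why: Twofold Tsuji–Wacker oxidation places both carbonyls at the internal carbons of the terminal alkenes and tolerates the β-silyloxy group, giving an achiral diketone.

Step 3
Reactants: 3 4-[(tert-butyldimethylsilyl)oxy]heptane-2,6-dione
Product: 5 (R)-5-[(tert-butyldimethylsilyl)oxy]-3-methylcyclohex-2-en-1-one, via ketol 4 (not isolated)
Conditions: 9-amino-9-deoxy-epi-quinidine (20 mol %), AcOH (60 mol %), toluene, −15 °C → rt
Reagents that add atoms: none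
Why: Primary-amine (enamine) catalysed desymmetrising intramolecular aldol condensation (6-enolexo) of a 4-substituted heptane-2,6-dione, in which the chiral amine selects one of the two enantiotopic acetonyl arms as donor and thereby fixes C8.

Step 4
Reactants: 5 (R)-5-[(tert-butyldimethylsilyl)oxy]-3-methylcyclohex-2-en-1-one; 6 allene (propa-1,2-diene)
Product: 7 (1R,4R,6R)-4-[(tert-butyldimethylsilyl)oxy]-6-methyl-8-methylidenebicyclo[4.2.0]octan-2-one
Conditions: hν (medium-pressure Hg lamp, uranium-glass filter, λ > 340 nm), allene (excess), THF, −78 °C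
Reagents that add atoms: none
Why: The triplet enone bonds through its α-carbon C5 to the central allene carbon to give an allyl/tertiary-alkyl 1,4-biradical, which after spin inversion collapses between the allyl terminus C1 and C10; the closest known reaction type is the head-to-head [2+2] photocycloaddition of allene to 3-alkylcyclohex-2-enones. The four-membered ring C10–C1–C4–C5 is thus closed stepwise on one enone face, and only the cis ring fusion is expected to persist (a trans-fused isomer would epimerise at C5). Both new stereocentres derive from C8: the pyramidalised C10 should form its new bond axially in the half-chair that keeps the 8-silyloxy group equatorial, that is anti to it, and C5 follows from the cis fusion. The step needs head-to-head regiochemistry (C4 and not C1 on C5), which formation of the allyl radical secures, and anti facial selectivity, which the C8 substituent secures. The long-wavelength filter and limited conversion per pass should suppress 1,3-acyl shift of the β,γ-unsaturated ketone product. The ring strain stored here drives the ring opening in step 12.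

Step 5
Reactants: 7 photoadduct; 8 ethyl glyoxylate
Product: 10 ethyl 2-{4-[(tert-butyldimethylsilyl)oxy]-6-methyl-8-methylidene-2-oxobicyclo[4.2.0]octan-3-yl}-2-hydroxyacetate (C7 side chain α; C11 epimers), via lithium enolate 9 (not isolated)
Conditions: LDA, THF, −78 °C; then 8 (freshly distilled), −78 °C; aq NH4Cl
Reagents that add atoms: none
Why: Kinetic deprotonation by the bulky amide should occur at the C7 methylene and not at the hindered ring-fusion methine C5, and the aldol addition to the very electrophilic glyoxylate should take place anti to the adjacent 8-silyloxy group (1,2-induction), placing the side chain on the α-face, while the C11 carbinol mixture is planarised again in step 8.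

Step 6
Reactants: 10 aldol adduct
Product: 11 ethyl 2-[(tert-butyldimethylsilyl)oxy]-2-{4-[(tert-butyldimethylsilyl)oxy]-6-methyl-8-methylidene-2-oxobicyclo[4.2.0]octan-3-yl}acetate
Conditions: TBSOTf, 2,6-lutidine, CH2Cl2, −78 °C
Reagents that add atoms: tert-butyldimethylsilyl trifluoromethanesulfonate, CC(C)(C)[Si](C)(C)OS(=O)(=O)C(F)(F)F
Why: O-Silylation of the α-hydroxy ester blocks retro-aldol cleavage and protects the oxygen that ends as the C11 acetoxy oxygen, without touching a stereocentre.

Step 7
Reactants: 11 bis-silyl keto ester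
Product: 13 cis-fused γ-lactone (O6α–C12; 8β-OTBS; 11-OTBS epimers; methylidenecyclobutane), via lithium alkoxide 12 (not isolated)
Conditions: L-Selectride, THF, −78 → 0 °C; aq NH4Cl; PPTS (cat.), toluene, 50 °C if lactonisation is incomplete
Reagents that add atoms: none
Why: The bulky hydride should attack the C6 ketone equatorially from the β-face because the axial C10–C1 bond of the cyclobutane shields the α-face, and the resulting axial 6α-alkoxide is cis to the C7 side chain and closes the five-membered lactone by acyl substitution with loss of ethoxide.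

Step 8
Reactants: 13 α-silyloxy lactone
Product: 15 11-methyl-11-silyloxy lactone (methyl syn to H7), via lithium enolate 14 (not isolated)
Conditions: LDA, THF, −78 °C; MeI, DMPU, −78 → −40 °C
Reagents that add atoms: iodomethane, CI
Why: In this lactone-enolate alkylation iodomethane should enter on the convex face of the cis-fused bicycle, syn to H7 and anti to the C8 branch, so that the methyl ends on the H6/H7 side and the oxygen on the C8 side as required at C11.

Step 9
Reactants: 15 methylidenecyclobutane lactone
Product: 17 cyclobutanone (C4=O), via ozonide 16 (not isolated)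
Conditions: O3, CH2Cl2, −78 °C; Me2S, −78 °C → rt
Reagents that add atoms: ozone, [O-][O+]=O
Why: Ozonolysis with reductive work-up cleaves the only C=C bond, and because O6 is already acylated the new C4 ketone cannot enter a 1,3-dicarbonyl cleavage.

Step 10
Reactants: 17 cyclobutanone
Product: 19 cyclobutenyl triflate (C1=C4–OTf), via potassium enolate 18 (not isolated)
Conditions: KHMDS, THF, −78 °C; PhNTf2, −78 → 0 °C
Reagents that add atoms: N-phenylbis(trifluoromethanesulfonimide), O=S(=O)(N(c1ccccc1)S(=O)(=O)C(F)(F)F)C(F)(F)F
Why: Kinetic enolisation should take the unhindered C1 methylene and not the ring-fusion methine C5, and O-sulfonylation of the enolate gives the alkenyl triflate, the lactone having no α-hydrogen left.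

Step 11
Reactants: 19 cyclobutenyl triflate
Product: 20 cis-fused 1-methylcyclobutene (C1H=C4–CH3)
Conditions: Pd(PPh3)4 (5 mol %), MeZnCl, THF, rt
Reagents that add atoms: methylzinc chloride, C[Zn]Cl
Why: Negishi coupling of an alkenyl triflate installs C15 on C4 under conditions that lactone and silyl ethers tolerate.

Step 12
Reactants: 20 1-methylcyclobutene; 21 ethylene
Product: 22 8β,11-bis[(tert-butyldimethylsilyl)oxy]-elema-1,3-dien-12,6-olide (vinyl on C10 and isopropenyl on C5, both α)
Conditions: Grubbs II (5 mol %), ethylene (1 atm), CH2Cl2, rt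
Reagents that add atoms: none
Why: Ring-opening metathesis with ethylene (ethenolysis) of the trisubstituted cyclobutene is driven and made irreversible by release of the ring strain, leaves C5 and C10 untouched so that vinyl and isopropenyl emerge cis, and gives two alkenes too hindered for secondary metathesis.

Step 13
Reactants: 22 bis-silyl ether
Product: 23 8β,11-dihydroxy-elema-1,3-dien-12,6-olide
Conditions: HF·pyridine, pyridine/THF, 0 °C → rt
Reagents that add atoms: none
Why: Fluoride-driven cleavage of both silyl ethers through Si–F bond formation should leave the lactone and both alkenes untouched under buffered conditions.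

Step 14
Reactants: 23 diol; 24 3-methylbut-3-enoic acid
Product: 25 11-hydroxy-8β-(3-methylbut-3-enoyloxy)-elema-1,3-dien-12,6-olide
Conditions: EDC·HCl, DMAP (10 mol %), CH2Cl2, 0 °C
Reagents that add atoms: none
Why: Steglich esterification should acylate the secondary equatorial C8 hydroxyl with retention while the tertiary C11 hydroxyl stays free, and low temperature with little DMAP keeps the β,γ-unsaturated acyl group out of conjugation.

Step 15
Reactants: 25 hydroxy ester
Product: 26 target CNP0106639.1
Conditions: Ac2O, DMAP, Et3N, CH2Cl2, 0 °C → rt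
Reagents that add atoms: acetic anhydride, CC(=O)OC(C)=O
Why: DMAP-catalysed acetylation of the remaining tertiary α-hydroxy lactone completes the target without change at any stereocentre.

**Compound list**

1 | hepta-1,6-dien-4-ol | C=CCC(O)CC=C | starting material
2 | tert-butyl(hepta-1,6-dien-4-yloxy)dimethylsilane | C=CCC(O[Si](C)(C)C(C)(C)C)CC=C | intermediate
3 | 4-[(tert-butyldimethylsilyl)oxy]heptane-2,6-dione | CC(=O)CC(O[Si](C)(C)C(C)(C)C)CC(C)=O | intermediate
4 | (5R)-5-[(tert-butyldimethylsilyl)oxy]-3-hydroxy-3-methylcyclohexan-1-one (ketol, C3 epimers, not isolated) | CC1(O)CC(=O)C[C@H](O[Si](C)(C)C(C)(C)C)C1 | intermediate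
5 | (R)-5-[(tert-butyldimethylsilyl)oxy]-3-methylcyclohex-2-en-1-one | CC1=CC(=O)C[C@H](O[Si](C)(C)C(C)(C)C)C1 | intermediate
6 | allene (propa-1,2-diene) | C=C=C | starting material
7 | (1R,4R,6R)-4-[(tert-butyldimethylsilyl)oxy]-6-methyl-8-methylidenebicyclo[4.2.0]octan-2-one (cis-fused, cyclobutane anti to OTBS) | C=C1C[C@]2(C)C[C@@H](O[Si](C)(C)C(C)(C)C)CC(=O)[C@H]12 | intermediate
8 | ethyl glyoxylate (ethyl 2-oxoacetate) | CCOC(=O)C=O | starting material
9 | lithium enolate of 7 (C6–OLi, C6=C7; not isolated) | C=C1C[C@]2(C)C[C@@H](O[Si](C)(C)C(C)(C)C)C=C(O[Li])[C@H]12 | intermediate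
10 | ethyl 2-{4-[(tert-butyldimethylsilyl)oxy]-6-methyl-8-methylidene-2-oxobicyclo[4.2.0]octan-3-yl}-2-hydroxyacetate (side chain α at C7, trans to 8-OTBS; C11 epimers) | C=C1C[C@]2(C)C[C@@H](O[Si](C)(C)C(C)(C)C)[C@H](C(O)C(=O)OCC)C(=O)[C@H]12 | intermediate
11 | O-TBS ether of 10 | C=C1C[C@]2(C)C[C@@H](O[Si](C)(C)C(C)(C)C)[C@H](C(O[Si](C)(C)C(C)(C)C)C(=O)OCC)C(=O)[C@H]12 | intermediate
12 | lithium 6α-alkoxide of the reduced ester (not isolated) | C=C1C[C@]2(C)C[C@@H](O[Si](C)(C)C(C)(C)C)[C@H](C(O[Si](C)(C)C(C)(C)C)C(=O)OCC)[C@H](O[Li])[C@H]12 | intermediate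
13 | cis-fused γ-lactone (O6α–C12), 8β-OTBS, 11-OTBS (C11 epimers), methylidenecyclobutane | C=C1C[C@]2(C)C[C@@H](O[Si](C)(C)C(C)(C)C)[C@H]3[C@H](OC(=O)C3O[Si](C)(C)C(C)(C)C)[C@H]12 | intermediate
14 | lithium enolate of 13 (C11=C12–OLi; not isolated) | C=C1C[C@]2(C)C[C@@H](O[Si](C)(C)C(C)(C)C)[C@H]3[C@H](OC(O[Li])=C3O[Si](C)(C)C(C)(C)C)[C@H]12 | intermediate
15 | 11-methyl-11-OTBS lactone (methyl syn to H7), methylidenecyclobutane | C=C1C[C@]2(C)C[C@@H](O[Si](C)(C)C(C)(C)C)[C@H]3[C@H](OC(=O)[C@@]3(C)O[Si](C)(C)C(C)(C)C)[C@H]12 | intermediate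
16 | ozonide of 15 (spiro-1,2,4-trioxolane at C4; not isolated) | C1OC2(OO1)C[C@]3(C)C[C@@H](O[Si](C)(C)C(C)(C)C)[C@H]4[C@H](OC(=O)[C@@]4(C)O[Si](C)(C)C(C)(C)C)[C@H]23 | intermediate
17 | cyclobutanone (C4=O) lactone | O=C1C[C@]2(C)C[C@@H](O[Si](C)(C)C(C)(C)C)[C@H]3[C@H](OC(=O)[C@@]3(C)O[Si](C)(C)C(C)(C)C)[C@H]12 | intermediate
18 | potassium enolate of 17 (C1=C4–OK; not isolated) | [K]OC1=C[C@]2(C)C[C@@H](O[Si](C)(C)C(C)(C)C)[C@H]3[C@H](OC(=O)[C@@]3(C)O[Si](C)(C)C(C)(C)C)[C@H]12 | intermediate
19 | cyclobutenyl triflate (C1=C4–OTf) | O=S(=O)(OC1=C[C@]2(C)C[C@@H](O[Si](C)(C)C(C)(C)C)[C@H]3[C@H](OC(=O)[C@@]3(C)O[Si](C)(C)C(C)(C)C)[C@H]12)C(F)(F)F | intermediate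
20 | cis-fused 1-methylcyclobutene lactone (C1H=C4–CH3) | CC1=C[C@]2(C)C[C@@H](O[Si](C)(C)C(C)(C)C)[C@H]3[C@H](OC(=O)[C@@]3(C)O[Si](C)(C)C(C)(C)C)[C@H]12 | intermediate
21 | ethylene | C=C | starting material
22 | 8β,11-bis[(tert-butyldimethylsilyl)oxy]-elema-1,3-dien-12,6-olide | C=C[C@]1(C)C[C@@H](O[Si](C)(C)C(C)(C)C)[C@H]2[C@H](OC(=O)[C@@]2(C)O[Si](C)(C)C(C)(C)C)[C@@H]1C(=C)C | intermediate
23 | 8β,11-dihydroxy-elema-1,3-dien-12,6-olide | C=C[C@]1(C)C[C@@H](O)[C@H]2[C@H](OC(=O)[C@@]2(C)O)[C@@H]1C(=C)C | intermediate
24 | 3-methylbut-3-enoic acid | C=C(C)CC(=O)O | starting material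
25 | 11-hydroxy-8β-(3-methylbut-3-enoyloxy)-elema-1,3-dien-12,6-olide | C=C[C@]1(C)C[C@@H](OC(=O)CC(=C)C)[C@H]2[C@H](OC(=O)[C@@]2(C)O)[C@@H]1C(=C)C | intermediate
26 | target CNP0106639.1: 3-acetoxy-6-ethenyl-3,6-dimethyl-2-oxo-7-(prop-1-en-2-yl)octahydro-1-benzofuran-4-yl 3-methylbut-3-enoate (faces as in the convention) | C=C[C@]1(C)C[C@@H](OC(=O)CC(=C)C)[C@H]2[C@H](OC(=O)[C@@]2(C)OC(C)=O)[C@@H]1C(=C)C | target

**Step count and risks**

Total step count: 15. Longest linear sequence: 15 steps (from 1).

Steps most likely to fail:

Step 4. Facial selectivity may be insufficient, with addition syn to the silyloxy group competing, and adduct may be lost to secondary photoreaction. The fallback sets out from 6 and comes back at 7. It removes the need for 1,3-induction by forming the cyclobutane first and adding the C8 oxygen afterwards. Irradiation of commercial 3-methylcyclohex-2-en-1-one with 6 should give the racemic head-to-head adduct F1. Dehydrogenation with IBX should give the bicyclic enone F2; only the C7=C8 bond can form because C10 has no hydrogen. Alkaline hydrogen peroxide should epoxidise from the β-face, the axial C10–C1 bond shielding the α-face, to give the epoxy ketone F3. Reductive opening of the Cα–O bond with sodium phenylselenide (from (PhSe)2 and NaBH4, AcOH) should give the β-hydroxy ketone F4 as the racemate. Lipase-catalysed acylation with vinyl acetate should remove the unwanted enantiomer as the acetate F5. Silylation of the remaining enantiomer of F4 (TBSCl, imidazole) gives 7.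

Step 5. The enolate may form partly at C5, the aldol may show poor facial selectivity at C7, and the β-hydroxy ketone may undergo retro-aldol cleavage. The fallback sets out from 7 and comes back at 13. It sets C7 under thermodynamic control and brings in the C11 oxygen by enolate oxidation. Alkylation of the lithium enolate of 7 with ethyl bromoacetate should give the keto ester F6, whose C7 centre is equilibrated with DBU to the trans-diequatorial arrangement. L-Selectride reduction as in step 7 gives the lithium alkoxide F7 (not isolated), which closes to the lactone F8. KHMDS followed by 2-(phenylsulfonyl)-3-phenyloxaziridine should hydroxylate the lactone enolate to the α-hydroxy lactone F9; either C11 epimer serves. TBSOTf/2,6-lutidine then gives 13.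

Step 3. Enantioselectivity may erode with a silyloxy substituent, and silanol may be eliminated from the β-silyloxy ketone under amine catalysis. The fallback sets out from 3 and comes back at 5. It replaces asymmetric catalysis by enzymatic resolution. Cyclisation of 3 with pyrrolidine/AcOH should give the racemic enone F10. Luche reduction (NaBH4, CeCl3, MeOH) should give the racemic cis-allylic alcohol F11, with the hydroxyl equatorial by axial hydride attack. A lipase with vinyl acetate should acylate the enantiomer with the (R)-configured allylic carbinol, which by the usual enantiopreference for cyclic allylic alcohols is the one with the wanted C8 configuration, to give the allylic acetate F12. After separation from the unreacted enantiomer, methanolysis (K2CO3, MeOH) and MnO2 oxidation of the enantiopure alcohol return 5.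

Further compounds
F1 | step 4 | rac-cis-6-methyl-8-methylidenebicyclo[4.2.0]octan-2-one (one enantiomer drawn) | C=C1C[C@]2(C)CCCC(=O)[C@H]12
F2 | step 4 | rac-cis-6-methyl-8-methylidenebicyclo[4.2.0]oct-3-en-2-one (one enantiomer drawn) | C=C1C[C@]2(C)CC=CC(=O)[C@H]12
F3 | step 4 | rac-3,4-epoxy-6-methyl-8-methylidenebicyclo[4.2.0]octan-2-one, epoxide on the β-face (one enantiomer drawn) | C=C1C[C@]2(C)C[C@H]3O[C@H]3C(=O)[C@H]12
F4 | step 4 | 4-hydroxy-6-methyl-8-methylidenebicyclo[4.2.0]octan-2-one (desilyl-7; racemic before resolution) | C=C1C[C@]2(C)C[C@@H](O)CC(=O)[C@H]12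
F5 | step 4 | acetate of the enantiomer of F4 | C=C1C[C@@]2(C)C[C@H](OC(C)=O)CC(=O)[C@@H]12
F6 | step 5 | ethyl 2-{4-[(tert-butyldimethylsilyl)oxy]-6-methyl-8-methylidene-2-oxobicyclo[4.2.0]octan-3-yl}acetate (side chain α) | C=C1C[C@]2(C)C[C@@H](O[Si](C)(C)C(C)(C)C)[C@H](CC(=O)OCC)C(=O)[C@H]12
F7 | step 5 | lithium 6α-alkoxide of reduced F6 (not isolated) | C=C1C[C@]2(C)C[C@@H](O[Si](C)(C)C(C)(C)C)[C@H](CC(=O)OCC)[C@H](O[Li])[C@H]12
F8 | step 5 | cis-fused γ-lactone with C11H2 | C=C1C[C@]2(C)C[C@@H](O[Si](C)(C)C(C)(C)C)[C@H]3[C@H](OC(=O)C3)[C@H]12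
F9 | step 5 | 11-hydroxy lactone (C11 configuration inconsequential) | C=C1C[C@]2(C)C[C@@H](O[Si](C)(C)C(C)(C)C)[C@H]3[C@H](OC(=O)C3O)[C@H]12
F10 | step 3 | rac-5-[(tert-butyldimethylsilyl)oxy]-3-methylcyclohex-2-en-1-one | CC1=CC(=O)CC(O[Si](C)(C)C(C)(C)C)C1
F11 | step 3 | cis-5-[(tert-butyldimethylsilyl)oxy]-3-methylcyclohex-2-en-1-ol (racemic before resolution; wanted enantiomer drawn) | CC1=C[C@H](O)C[C@H](O[Si](C)(C)C(C)(C)C)C1
F12 | step 3 | acetate of the wanted enantiomer of F11 | CC1=C[C@H](OC(C)=O)C[C@H](O[Si](C)(C)C(C)(C)C)C1
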